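**Plan**

1. Retrosynthesis: the four O–Si bonds of a fully silylated precursor are cut first. The C2–C1′ bond between the chromanone and the B-ring arene is cut next, giving a 5,7,8-trisilyloxychromone and an arylboronic acid.
2. The enabling feature is the vinylogous ester O1–C2=C3–C4=O of the pyranone ring (ring C) at the chromone oxidation level. C2 is its β-carbon, flat and prochiral, so an aryl–rhodium species can add there, join both halves and create the only stereocentre in one event.
3. Chromone half: ring A is bought as a tetramethoxybenzene. Acetylation with ortho-demethylation, then enaminone cyclisation, closes ring C through the O1–C2 bond, and the methyl ethers are exchanged for silyl ethers.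
4. Boronic acid half: ring B is bought as 4-bromo-2-iodophenol. The isopentenyl chain is joined at C3′ by an iodine-selective Negishi coupling and the bromide is converted into the boronic acid.
5. Forward order: ring A, ring C, (separately) the chain on ring B, ring B onto C2, then desilylation with buffered fluoride. Silyl ethers are used because the target tolerates neither acid (isopentenyl phenol), hydrogen (alkene) nor base (C2 and the A-ring pattern).
6. Stereochemistry: C2 (S) comes from the chiral bisphosphine on rhodium in the conjugate arylation; no later step is basic enough to open the pyranone.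

Key step: step 8

Assumption: the (S)-configured biaryl bisphosphine is taken to deliver the aryl group to the chromone face that gives 2S, by analogy with the face selection in rhodium-catalysed arylation of cyclic enones. If a first small batch shows the opposite sense, the (R)-ligand is used and nothing else changes.

**Step 1**
Reactants: 1 1,2,3,5-tetramethoxybenzene
Product: 2 1-(2-hydroxy-3,4,6-trimethoxyphenyl)ethan-1-one
Conditions: AcCl (1.2 equiv), AlCl3 (2.5 equiv), Et2O, 0 °C → rt; aq. HCl work-up
Reagents that add atoms: acetyl chloride, CC(Cl)=O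
Why: Friedel–Crafts acetylation should occur at one of the two equivalent free positions of the electron-rich arene, and AlCl3 should then cleave, through the six-membered ketone–aluminium chelate, the ortho methoxyl that is buttressed by a neighbouring methoxyl, so the free OH that later becomes O1 sits next to the 3-methoxyl.

**Step 2**
Reactants: 2 1-(2-hydroxy-3,4,6-trimethoxyphenyl)ethan-1-one
Product: 4 5,7,8-trimethoxy-4H-chromen-4-one, via enaminone 3 (not isolated)
Conditions: DMF-DMA (2 equiv), toluene, 100 °C; evaporate; conc. HCl, CH2Cl2, 40 °C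
Reagents that add atoms: N,N-dimethylformamide dimethyl acetal, COC(OC)N(C)C
Why: Condensation of the methyl ketone with the amide acetal gives the enaminone, and acid then drives intramolecular oxa-Michael addition of the single free phenol and loss of dimethylamine (the enaminone route to 2,3-unsubstituted chromones), which closes ring C with the 5,7,8-pattern fixed by step 1.

**Step 3**
Reactants: 4 5,7,8-trimethoxy-4H-chromen-4-one
Product: 5 5,7,8-trihydroxy-4H-chromen-4-one
Conditions: BBr3 (7 equiv), CH2Cl2, −78 °C → rt, argon; then ice-water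
Reagents that add atoms: none
Why: Lewis-acid cleavage of aryl methyl ethers by BBr3 should remove all three methyl groups under anhydrous conditions, which avoids the hydrolytic pyranone opening and reclosure (Wessely–Moser rearrangement) that hot HBr or HI would risk.

**Step 4**
Reactants: 5 5,7,8-trihydroxy-4H-chromen-4-one
Product: 6 5,7,8-tris[(tert-butyldimethylsilyl)oxy]-4H-chromen-4-one
Conditions: TBSOTf (3.6 equiv), 2,6-lutidine (5 equiv), CH2Cl2, 0 °C → rt, argon; chromatography on Et3N-deactivated silica
Reagents that add atoms: tert-butyldimethylsilyl trifluoromethanesulfonate, CC(C)(C)[Si](C)(C)OS(=O)(=O)C(F)(F)F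
Why: O-Silylation with the silyl triflate is strong enough to cap the hydrogen-bonded 5-OH as well as the 7,8-catechol, and the silyl ethers both prevent phenoxide or 5-O/4-O chelate binding to rhodium later and leave under buffered fluoride at the end.

**Step 5**
Reactants: 7 4-bromo-2-iodophenol
Product: 8 (4-bromo-2-iodophenoxy)(tert-butyl)dimethylsilane
Conditions: TBSCl (1.2 equiv), imidazole (2.5 equiv), DMF, rt
Reagents that add atoms: tert-butyldimethylsilyl chloride, CC(C)(C)[Si](C)(C)Cl
Why: Imidazole-promoted O-silylation of a phenol is routine and masks the acidic OH before the organozinc and organolithium steps.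

**Step 6**
Reactants: 8 (4-bromo-2-iodophenoxy)(tert-butyl)dimethylsilane; 9 4-bromo-2-methylbut-1-ene
Product: 11 [4-bromo-2-(3-methylbut-3-en-1-yl)phenoxy](tert-butyl)dimethylsilane, via homoallylzinc bromide 10 (not isolated)
Conditions: 9 (1.5 equiv), Zn dust (TMSCl/1,2-dibromoethane-activated), LiCl, THF, 40 °C; then 8, PdCl2(dppf) (3 mol %), THF, rt
Reagents that add atoms: none
Why: In this Negishi sp3–sp2 coupling, oxidative addition to the C–I bond should be much faster than to the C–Br bond at room temperature, and the wide-bite-angle dppf ligand should favour reductive elimination over β-hydride elimination of the primary alkyl–palladium intermediate.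

**Step 7**
Reactants: 11 [4-bromo-2-(3-methylbut-3-en-1-yl)phenoxy](tert-butyl)dimethylsilane
Product: 14 [4-[(tert-butyldimethylsilyl)oxy]-3-(3-methylbut-3-en-1-yl)phenyl]boronic acid, via aryllithium 12 (not isolated), via lithium triisopropoxyborate 13 (not isolated)
Conditions: n-BuLi (1.05 equiv), THF, −78 °C; B(OiPr)3 (1.5 equiv), −78 °C → rt; 1 M HCl to pH 5, 0 °C
Reagents that add atoms: triisopropyl borate, CC(C)OB(OC(C)C)OC(C)C; water, O
Why: Bromine–lithium exchange followed by electrophilic borylation and mild hydrolysis is a standard route to arylboronic acids, and the aryl silyl ether and the isolated alkene are inert to n-BuLi at −78 °C.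

**Step 8**
Reactants: 6 5,7,8-tris[(tert-butyldimethylsilyl)oxy]-4H-chromen-4-one; 14 [4-[(tert-butyldimethylsilyl)oxy]-3-(3-methylbut-3-en-1-yl)phenyl]boronic acid
Product: 15 (2S)-5,7,8-tris[(tert-butyldimethylsilyl)oxy]-2-[4-[(tert-butyldimethylsilyl)oxy]-3-(3-methylbut-3-en-1-yl)phenyl]-2,3-dihydro-4H-chromen-4-one
Conditions: [Rh(OH)(cod)]2 (2.5 mol %), (S)-MeO-F12-BIPHEP [(S)-6,6′-dimethoxy-2,2′-bis[bis(3,4,5-trifluorophenyl)phosphino]-1,1′-biphenyl] (5.5 mol %), 14 (2 equiv), CH2Cl2/H2O (10:1), 30 °C, argon, no added base
Reagents that add atoms: none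
Why: In this Hayashi–Miyaura-type asymmetric 1,4-addition the Rh(I)–OH complex transmetalates with 14 to an aryl–Rh(I) species, the C2=C3 bond of the pyranone of 6 coordinates, and migratory insertion transfers the aryl group to C2, the β-carbon of the vinylogous ester O1–C2=C3–C4=O, giving an oxa-π-allyl rhodium enolate that water protonates at C3 with return of Rh–OH. The closest known reaction type is the rhodium/bisphosphine-catalysed enantioselective conjugate addition of arylboronic acids to chromones, which gives 2-arylchroman-4-ones. No ring is closed: the pyranone ring is carried in intact and only moves from the 4H-pyran-4-one to the 2,3-dihydro level. The one new stereocentre, C2, is set under catalyst control, because the C2-symmetric (S)-biaryl bisphosphine should block one enantioface of the bound C2=C3 bond in the insertion step so that the aryl group arrives on the face that gives 2S. The step needs 1,4- over 1,2-addition and a single addition, which the soft aryl–Rh(I) nucleophile and the loss of the enone after one insertion should secure, and it needs the isolated 1,1-disubstituted alkene left alone, which should hold because aryl–Rh(I) does not insert into unactivated alkenes and no Rh–H is formed. It also needs the product not to reopen by retro-oxa-Michael loss of the C8a phenoxide, which the base-free medium and the fast turnover of the electron-poor ligand at 30 °C should secure.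

**Step 9**
Reactants: 15 (2S)-5,7,8-tris[(tert-butyldimethylsilyl)oxy]-2-[4-[(tert-butyldimethylsilyl)oxy]-3-(3-methylbut-3-en-1-yl)phenyl]-2,3-dihydro-4H-chromen-4-one
Product: 16 (2S)-5,7,8-trihydroxy-2-[4-hydroxy-3-(3-methylbut-3-en-1-yl)phenyl]-2,3-dihydro-4H-chromen-4-one
Conditions: TBAF (5 equiv)/AcOH (5.5 equiv) premixed, degassed THF, 0 °C, argon; pH 5 buffer work-up
Reagents that add atoms: none
Why: Fluoride-mediated cleavage of the four aryl silyl ethers, buffered by acetic acid so that each phenoxide is protonated as it forms, should free the phenols without the acid that would cyclise the isopentenyl phenol to a chroman, without hydrogen, and without the base that would enolise C3, open the pyranone and so racemise C2 or scramble the A ring.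

**Compound list**

1 | 1,2,3,5-tetramethoxybenzene | COc1cc(OC)c(OC)c(OC)c1 | starting material
2 | 1-(2-hydroxy-3,4,6-trimethoxyphenyl)ethan-1-one | CC(=O)c1c(O)c(OC)c(OC)cc1OC | intermediate
3 | (E)-3-(dimethylamino)-1-(2-hydroxy-3,4,6-trimethoxyphenyl)prop-2-en-1-one (enaminone, not isolated) | CN(C)/C=C/C(=O)c1c(O)c(OC)c(OC)cc1OC | intermediate
4 | 5,7,8-trimethoxy-4H-chromen-4-one | COc1cc(OC)c2c(=O)ccoc2c1OC | intermediate
5 | 5,7,8-trihydroxy-4H-chromen-4-one | O=c1ccoc2c(O)c(O)cc(O)c12 | intermediate
6 | 5,7,8-tris[(tert-butyldimethylsilyl)oxy]-4H-chromen-4-one | CC(C)(C)[Si](C)(C)Oc1cc(O[Si](C)(C)C(C)(C)C)c2c(=O)ccoc2c1O[Si](C)(C)C(C)(C)C | intermediate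
7 | 4-bromo-2-iodophenol | Oc1ccc(Br)cc1I | starting material
8 | (4-bromo-2-iodophenoxy)(tert-butyl)dimethylsilane | CC(C)(C)[Si](C)(C)Oc1ccc(Br)cc1I | intermediate
9 | 4-bromo-2-methylbut-1-ene | C=C(C)CCBr | starting material
10 | (3-methylbut-3-en-1-yl)zinc bromide (not isolated) | C=C(C)CC[Zn]Br | intermediate
11 | [4-bromo-2-(3-methylbut-3-en-1-yl)phenoxy](tert-butyl)dimethylsilane | C=C(C)CCc1cc(Br)ccc1O[Si](C)(C)C(C)(C)C | intermediate
12 | [4-[(tert-butyldimethylsilyl)oxy]-3-(3-methylbut-3-en-1-yl)phenyl]lithium (not isolated) | [Li]c1ccc(O[Si](C)(C)C(C)(C)C)c(CCC(C)=C)c1 | intermediate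
13 | lithium [4-[(tert-butyldimethylsilyl)oxy]-3-(3-methylbut-3-en-1-yl)phenyl]tri(propan-2-yloxy)borate (not isolated) | C=C(C)CCc1cc([B-](OC(C)C)(OC(C)C)OC(C)C)ccc1O[Si](C)(C)C(C)(C)C.[Li+] | intermediate
14 | [4-[(tert-butyldimethylsilyl)oxy]-3-(3-methylbut-3-en-1-yl)phenyl]boronic acid | C=C(C)CCc1cc(B(O)O)ccc1O[Si](C)(C)C(C)(C)C | intermediate
15 | (2S)-5,7,8-tris[(tert-butyldimethylsilyl)oxy]-2-[4-[(tert-butyldimethylsilyl)oxy]-3-(3-methylbut-3-en-1-yl)phenyl]-2,3-dihydro-4H-chromen-4-one | C=C(C)CCc1cc([C@@H]2CC(=O)c3c(O[Si](C)(C)C(C)(C)C)cc(O[Si](C)(C)C(C)(C)C)c(O[Si](C)(C)C(C)(C)C)c3O2)ccc1O[Si](C)(C)C(C)(C)C | intermediate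
16 | (2S)-5,7,8-trihydroxy-2-[4-hydroxy-3-(3-methylbut-3-en-1-yl)phenyl]-2,3-dihydro-4H-chromen-4-one | C=C(C)CCc1cc([C@@H]2CC(=O)c3c(O)cc(O)c(O)c3O2)ccc1O | target

**Step count**

Total steps: 9. Longest linear sequence: 6 (steps 1, 2, 3, 4, 8, 9); the boronic acid branch (steps 5–7) is convergent.

**Steps most likely to fail**

Step 8. The three silyloxy donors and the peri 5-O-silyl group may make insertion of the C2=C3 bond slow, so that protodeboronation of the boronic acid outruns it, or the enantioface discrimination may be insufficient. The fallback sets out from 11 and 6 and comes back at 15. Bromide 11 is converted with magnesium (LiCl, THF) into [4-[(tert-butyldimethylsilyl)oxy]-3-(3-methylbut-3-en-1-yl)phenyl]magnesium bromide F1. F1 is added to 6 with CuBr·SMe2 (10 mol %) and TMSCl in THF at −40 °C, a copper-catalysed conjugate addition in which the silyl chloride activates the pyranone and traps the adduct. This should give racemic 5,7,8-tris[(tert-butyldimethylsilyl)oxy]-2-[4-[(tert-butyldimethylsilyl)oxy]-3-(3-methylbut-3-en-1-yl)phenyl]-4-[(trimethylsilyl)oxy]-2H-chromene F2. Aqueous NH4Cl work-up should hydrolyse it to racemic 5,7,8-tris[(tert-butyldimethylsilyl)oxy]-2-[4-[(tert-butyldimethylsilyl)oxy]-3-(3-methylbut-3-en-1-yl)phenyl]-2,3-dihydro-4H-chromen-4-one F3. Preparative chromatography on a chiral stationary phase then delivers the (2S)-enantiomer, compound 15, and the route continues with step 9.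

Step 9. Transient phenoxides may enolise C3 and open the pyranone by retro-oxa-Michael reaction, which would racemise C2 and allow reclosure onto the other ortho oxygen, and the free 5,8-dihydroxy ring may oxidise in air. The fallback sets out from 15 and comes back at 16. The silyl groups are exchanged for acetyl groups in one pot (KF, Ac2O, MeCN, 0 °C → rt), so that each phenoxide is acylated as it forms. This should give (2S)-2-[4-acetoxy-3-(3-methylbut-3-en-1-yl)phenyl]-4-oxo-3,4-dihydro-2H-chromene-5,7,8-triyl triacetate F4, which is stable, can be purified and allows the enantiomeric purity to be checked. Neutral methanolysis of the aryl acetates (NH4OAc, MeOH/H2O, rt, argon) should then give 16.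

Step 6. The homoallyl–palladium intermediate has allylic β-hydrogens, so β-hydride elimination to isoprene with hydrodeiodination of the arene may compete, or some coupling may occur at the C–Br bond. The fallback sets out from 7 and comes back at 11. Free phenol 7 undergoes a ligand-free Heck reaction at the C–I bond with but-3-en-2-ol (Pd(OAc)2, Bu4NCl, NaHCO3, DMF, 50 °C), in which β-hydride elimination towards the carbinol gives the ketone 4-(5-bromo-2-hydroxyphenyl)butan-2-one F5. Wittig methylenation (Ph3PCH3Br, KOtBu, 2.5 equiv, THF) should give 4-bromo-2-(3-methylbut-3-en-1-yl)phenol F6. Silylation (TBSCl, imidazole, DMF) then gives 11.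

**Further compounds**

F1 | step 8 | [4-[(tert-butyldimethylsilyl)oxy]-3-(3-methylbut-3-en-1-yl)phenyl]magnesium bromide | C=C(C)CCc1cc([Mg]Br)ccc1O[Si](C)(C)C(C)(C)C
F2 | step 8 | racemic 5,7,8-tris[(tert-butyldimethylsilyl)oxy]-2-[4-[(tert-butyldimethylsilyl)oxy]-3-(3-methylbut-3-en-1-yl)phenyl]-4-[(trimethylsilyl)oxy]-2H-chromene | C=C(C)CCc1cc(C2C=C(O[Si](C)(C)C)c3c(O[Si](C)(C)C(C)(C)C)cc(O[Si](C)(C)C(C)(C)C)c(O[Si](C)(C)C(C)(C)C)c3O2)ccc1O[Si](C)(C)C(C)(C)C
F3 | step 8 | racemic 5,7,8-tris[(tert-butyldimethylsilyl)oxy]-2-[4-[(tert-butyldimethylsilyl)oxy]-3-(3-methylbut-3-en-1-yl)phenyl]-2,3-dihydro-4H-chromen-4-one | C=C(C)CCc1cc(C2CC(=O)c3c(O[Si](C)(C)C(C)(C)C)cc(O[Si](C)(C)C(C)(C)C)c(O[Si](C)(C)C(C)(C)C)c3O2)ccc1O[Si](C)(C)C(C)(C)C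
F4 | step 9 | (2S)-2-[4-acetoxy-3-(3-methylbut-3-en-1-yl)phenyl]-4-oxo-3,4-dihydro-2H-chromene-5,7,8-triyl triacetate | C=C(C)CCc1cc([C@@H]2CC(=O)c3c(OC(C)=O)cc(OC(C)=O)c(OC(C)=O)c3O2)ccc1OC(C)=O
F5 | step 6 | 4-(5-bromo-2-hydroxyphenyl)butan-2-one | CC(=O)CCc1cc(Br)ccc1O
F6 | step 6 | 4-bromo-2-(3-methylbut-3-en-1-yl)phenol | C=C(C)CCc1cc(Br)ccc1O
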